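**Plan**

- Retrosynthesis: the C2 angelate and C6 anisate C–O bonds are cut first. C8=C9 is traced back to a C9 ketone and the C6 carbinol to a masked C6 ketone. Ring B is then cut at C7–C8 and C1–C10, a (4+3) disconnection into a ring A 2-ethoxydiene and the oxyallyl cation of 3-chlorobutan-2-one. The diene is cut at C5–C6 (Stille) and at C4–isopropyl (Grignard) back to (R)-4-silyloxycyclopent-2-enone.
- Enabling feature: removing C8–C9–C10 from ring B leaves the diene C7=C6(OEt)–C5=C1 anchored on ring A, and C8(CH3)–C9(=O)–C10 is a 1-methyl-2-oxyallyl unit whose carbonyl later becomes C8=C9.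
- Forward order: ring A is elaborated first (steps 1–5) and ring B is closed by the cycloaddition (step 6). Then the C6 ketone is unmasked, C5 is equilibrated, C6 is reduced and acylated, the C9 ketone is converted into the alkene, and the angelate goes on last.
- Stereochemistry: C2 comes from the starting enone. C4 is set by Grignard addition anti to the C2 silyl ether, and C1 by cycloaddition anti to the same group. C5 is set by equilibration to the trans-fused, hydrogen-bonded ketol, and C6 by hydroxyl-directed reduction. The Z ester comes from angelic acid, coupled without isomerisation.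

Key step: step 6

Remark on names: bicyclic compounds are named as daucanes (bicyclo[5.3.0]decane skeleton with CH3 on C1 and C8 and isopropyl on C4). Locants: C1 is the methyl-bearing ring-fusion carbon, C2–C4 are the other ring A carbons (C2 oxygenated CH, C4 the isopropyl carbinol), C5 is the ring-fusion CH, and C6–C10 follow round ring B (C6 oxygenated, C8 methyl-bearing). β is the face of the C1 methyl; in the target the C2 and C4 oxygens are β and H5 and the C6 oxygen are α.

Assumption: (R)-4-(tert-butyldimethylsilyloxy)cyclopent-2-en-1-one, tributyl(1-ethoxyethenyl)stannane and angelic acid are taken as commercial, the first in enantiopure form.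

**Route**

Step 1
Reactants: 1 (R)-4-(tert-butyldimethylsilyloxy)cyclopent-2-en-1-one
Product: 3 (R)-4-(tert-butyldimethylsilyloxy)-3-methylcyclopent-2-en-1-one, via TMS enol ether 2 (not isolated)
Conditions: Me2CuLi (from CuI and MeLi), TMSCl, THF, −78 °C; solvent exchange; Pd(OAc)2 (1.1 equiv), MeCN, rt
Reagents that add atoms: lithium dimethylcuprate, [Li+].C[Cu-]C
Why: Organocuprate conjugate addition anti to the silyloxy group with in-situ silyl trapping of the regiodefined enolate, followed by Saegusa–Ito oxidation, should return the enone with the methyl on the β-carbon; the carbinol centre is untouched and the transient methyl-bearing centre is erased.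

Step 2
Reactants: 3 (R)-4-(tert-butyldimethylsilyloxy)-3-methylcyclopent-2-en-1-one
Product: 4 (R)-4-(tert-butyldimethylsilyloxy)-2-iodo-3-methylcyclopent-2-en-1-one
Conditions: I2, pyridine, DMAP (cat.), CH2Cl2, rt
Reagents that add atoms: iodine, II
Why: Amine-mediated α-iodination of an enone (conjugate addition of the amine, iodination of the enolate, elimination) can only place iodine on the α-carbon and creates no stereocentre.

Step 3
Reactants: 4 (R)-4-(tert-butyldimethylsilyloxy)-2-iodo-3-methylcyclopent-2-en-1-one; 5 tributyl(1-ethoxyethenyl)stannane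
Product: 6 (R)-4-(tert-butyldimethylsilyloxy)-2-(1-ethoxyethenyl)-3-methylcyclopent-2-en-1-one
Conditions: PdCl2(PhCN)2 (cat.), AsPh3, CuI (cat.), NMP, rt to 50 °C; non-acidic work-up
Reagents that add atoms: none
Why: Stille coupling of an α-iodoenone with an α-alkoxyvinylstannane is a standard entry to 2-alkoxydienes, and the fluoride-free, non-acidic conditions should leave the silyl ether and the new enol ether intact.

Step 4
Reactants: 6 (R)-4-(tert-butyldimethylsilyloxy)-2-(1-ethoxyethenyl)-3-methylcyclopent-2-en-1-one; 7 isopropylmagnesium chloride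
Product: 8 (1R,4R)-4-(tert-butyldimethylsilyloxy)-2-(1-ethoxyethenyl)-3-methyl-1-(propan-2-yl)cyclopent-2-en-1-ol
Conditions: LaCl3·2LiCl, THF, 0 °C; NaHCO3 work-up
Reagents that add atoms: none
Why: Lanthanum-promoted Grignard 1,2-addition suppresses enolisation, reduction and conjugate addition, and the nucleophile should enter the nearly planar cyclopentenone on the face opposite to the silyloxy group, placing the new hydroxyl cis to it (1R).

Step 5
Reactants: 8 (1R,4R)-4-(tert-butyldimethylsilyloxy)-2-(1-ethoxyethenyl)-3-methyl-1-(propan-2-yl)cyclopent-2-en-1-ol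
Product: 9 tert-butyl{[(1R,4R)-3-(1-ethoxyethenyl)-2-methyl-4-(propan-2-yl)-4-(triethylsilyloxy)cyclopent-2-en-1-yl]oxy}dimethylsilane
Conditions: TESOTf, 2,6-lutidine, CH2Cl2, −78 to 0 °C
Reagents that add atoms: triethylsilyl trifluoromethanesulfonate, CC[Si](CC)(CC)OS(=O)(=O)C(F)(F)F
Why: Silyl triflate with a hindered pyridine base is the standard silylation of a hindered tertiary alcohol, and the excess base keeps the medium non-acidic so that the ethoxydiene survives.

Step 6
Reactants: 9 tert-butyl{[(1R,4R)-3-(1-ethoxyethenyl)-2-methyl-4-(propan-2-yl)-4-(triethylsilyloxy)cyclopent-2-en-1-yl]oxy}dimethylsilane; 10 3-chlorobutan-2-one (racemic)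
Product: 12 (1R,2R,4R)-2-(tert-butyldimethylsilyloxy)-6-ethoxy-4-(triethylsilyloxy)dauc-5-en-9-one (C8 epimer mixture), via 1-methyl-2-oxyallyl cation 11 (not isolated)
Conditions: Et3N, CF3CH2OH, 0 °C to rt; 10 in excess, added slowly
Reagents that add atoms: none
Why: Triethylamine enolises 10 and the ionising fluoroalcohol lets chloride leave, giving the 1-methyl-2-oxyallyl cation 11, which the electron-rich 2-ethoxydiene 9 should capture in a stepwise cationic (4+3) cycloaddition; the closest known reaction type is the oxyallyl cycloaddition of α-halo ketones with furans, cyclopentadiene and 2-oxygenated 1,3-dienes under amine/fluoroalcohol conditions. The unhindered enol ether terminus C7 attacks the more substituted, more electrophilic cation terminus C8, which produces an ethoxy-stabilised allyl cation over C6–C5–C1 and an enolate. Ring B then closes when the enolate CH2 carbon C10 bonds to C1, a seven-membered ring closure in which the enolate carbon attacks the far terminus of the allyl cation (endo with respect to the cationic π system), leaving the C5=C6 enol ether as a masked C6 ketone distinct from the C9 ketone. C1 is the new stereocentre that matters and is set by substrate control: C10 should arrive on the ring A face opposite to the adjacent C2 silyloxy group (the C4 silyloxy group lies on that same blocked face), which gives 1R with the methyl cis to the C2 oxygen, whereas C8 forms unselectively and is erased in step 11. The step needs regioselectivity (C10 and not C8 on C1), secured by the electronic match of C7 with C8 and by the reluctance of the crowded C1 to bond to the methyl-bearing terminus, and it needs closure at C1 rather than at C6, which the s-cis diene geometry favours by holding C10 over C1.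

Step 7
Reactants: 12 (1R,2R,4R)-2-(tert-butyldimethylsilyloxy)-6-ethoxy-4-(triethylsilyloxy)dauc-5-en-9-one (C8 epimer mixture)
Product: 13 (1R,2R,4R)-2-(tert-butyldimethylsilyloxy)-4-(triethylsilyloxy)daucane-6,9-dione (C5/C8 epimer mixture)
Conditions: oxalic acid (aq.), THF, 0 °C to rt
Reagents that add atoms: water, O
Why: Enol ether hydrolysis (protonation at C5, hydration of the oxocarbenium ion, loss of ethanol) is much faster than ionisation or cleavage of the tertiary silyl ether, so the β-silyloxy ketone should form with the C4 oxygen retained; the C5 configuration formed here is not relied upon.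

Step 8
Reactants: 13 (1R,2R,4R)-2-(tert-butyldimethylsilyloxy)-4-(triethylsilyloxy)daucane-6,9-dione (C5/C8 epimer mixture)
Product: 15 (1R,2R,4R,5R)-2-(tert-butyldimethylsilyloxy)-4-hydroxydaucane-6,9-dione (trans-fused; C8 epimers), via ketol epimer mixture 14 (not isolated)
Conditions: HF·pyridine, pyridine, THF, 0 °C to rt; then DBU (0.3 equiv), toluene, rt
Reagents that add atoms: none
Why: Buffered fluoride desilylation should cleave the tertiary TES ether in preference to the hindered secondary TBS ether, and amidine-base enolisation in a non-polar solvent then equilibrates C5 to the trans-fused ketol (H5 α, 5R), favoured because C6 lies anti to the isopropyl group and its carbonyl is hydrogen-bonded to the cis C4 hydroxyl, while no alkoxide is formed that could start a retro-aldol opening.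

Step 9
Reactants: 15 (1R,2R,4R,5R)-2-(tert-butyldimethylsilyloxy)-4-hydroxydaucane-6,9-dione (trans-fused; C8 epimers)
Product: 16 (1R,2R,4R,5S,6S)-2-(tert-butyldimethylsilyloxy)-4,6-dihydroxydaucan-9-one (C8 epimers)
Conditions: Me4NBH(OAc)3, MeCN/AcOH (1:1), −30 to 0 °C
Reagents that add atoms: none
Why: In this Evans–Saksena hydroxyl-directed reduction the C4 hydroxyl exchanges onto boron and delivers hydride to the β face of the C6 carbonyl, giving the 6α alcohol anti to the C4 hydroxyl (6S, H6 trans to H5; the C5 descriptor changes only through priorities), while the C9 ketone, which has no neighbouring hydroxyl, should not be reduced.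

Step 10
Reactants: 16 (1R,2R,4R,5S,6S)-2-(tert-butyldimethylsilyloxy)-4,6-dihydroxydaucan-9-one (C8 epimers); 17 4-methoxybenzoyl chloride
Product: 18 (1R,2R,4R,5S,6S)-2-(tert-butyldimethylsilyloxy)-4-hydroxy-9-oxodaucan-6-yl 4-methoxybenzoate (C8 epimers)
Conditions: Et3N, DMAP, CH2Cl2, 0 °C to rt
Reagents that add atoms: none
Why: DMAP-catalysed acylation with an acid chloride esterifies the only secondary hydroxyl, the tertiary C4 hydroxyl being inert under these conditions.

Step 11
Reactants: 18 (1R,2R,4R,5S,6S)-2-(tert-butyldimethylsilyloxy)-4-hydroxy-9-oxodaucan-6-yl 4-methoxybenzoate (C8 epimers)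
Product: 19 (1R,2R,4R,5S,6S)-2-(tert-butyldimethylsilyloxy)-4,9-bis(trimethylsilyloxy)dauc-8-en-6-yl 4-methoxybenzoate
Conditions: TMSCl, NaI, Et3N, MeCN, rt
Reagents that add atoms: chlorotrimethylsilane, C[Si](C)(C)Cl
Why: Enol silylation with iodotrimethylsilane generated in situ under equilibrating conditions should give the thermodynamic, tetrasubstituted C8=C9 silyl enol ether rather than the C9=C10 isomer, erasing C8; the tertiary hydroxyl is silylated at the same time, which protects it in the next two steps.

Step 12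
Reactants: 19 (1R,2R,4R,5S,6S)-2-(tert-butyldimethylsilyloxy)-4,9-bis(trimethylsilyloxy)dauc-8-en-6-yl 4-methoxybenzoate
Product: 21 (1R,2R,4R,5S,6S)-2-(tert-butyldimethylsilyloxy)-9-(trifluoromethanesulfonyloxy)-4-(trimethylsilyloxy)dauc-8-en-6-yl 4-methoxybenzoate, via caesium enolate 20 (not isolated)
Conditions: CsF, PhNTf2, DME, rt
Reagents that add atoms: N-phenylbis(trifluoromethanesulfonimide), O=S(=O)(N(c1ccccc1)S(=O)(=O)C(F)(F)F)C(F)(F)F
Why: Fluoride cleaves the enol Si–O bond to the regiodefined enolate without equilibration and O-triflation fixes the C8=C9 position (enol triflate formation from a regiospecifically generated enolate); fluoride is used because the ester rules out alkyllithium cleavage.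

Step 13
Reactants: 21 (1R,2R,4R,5S,6S)-2-(tert-butyldimethylsilyloxy)-9-(trifluoromethanesulfonyloxy)-4-(trimethylsilyloxy)dauc-8-en-6-yl 4-methoxybenzoate
Product: 22 (1R,2R,4R,5S,6S)-2-(tert-butyldimethylsilyloxy)-4-(trimethylsilyloxy)dauc-8-en-6-yl 4-methoxybenzoate
Conditions: Pd(OAc)2 (cat.), PPh3, HCO2H, Bu3N, DMF, 60 °C
Reagents that add atoms: none
Why: Palladium-catalysed formate reduction of an enol triflate (oxidative addition to zerovalent palladium, formate exchange, decarboxylation, reductive elimination) replaces OTf by H without moving the double bond, giving the C8=C9 trisubstituted alkene.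

Step 14
Reactants: 22 (1R,2R,4R,5S,6S)-2-(tert-butyldimethylsilyloxy)-4-(trimethylsilyloxy)dauc-8-en-6-yl 4-methoxybenzoate
Product: 23 (1R,2R,4R,5S,6S)-2,4-dihydroxydauc-8-en-6-yl 4-methoxybenzoate
Conditions: HF·pyridine, pyridine, THF, 0 °C to rt
Reagents that add atoms: none
Why: Fluoride-mediated desilylation removes the secondary TBS and tertiary TMS ethers; the pyridine buffer prevents HF addition to the alkene and the ester is stable.

Step 15
Reactants: 23 (1R,2R,4R,5S,6S)-2,4-dihydroxydauc-8-en-6-yl 4-methoxybenzoate; 24 angelic acid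
Product: 26 (1R,2R,4R,5S,6S)-4-hydroxy-6-(4-methoxybenzoyloxy)dauc-8-en-2-yl (Z)-2-methylbut-2-enoate (CNP0204191.1), via mixed anhydride 25 (not isolated)
Conditions: 24, 2,4,6-trichlorobenzoyl chloride, Et3N, toluene, rt; then 23, 80 °C (no DMAP)
Reagents that add atoms: none
Why: Yamaguchi-type esterification through the 2,4,6-trichlorobenzoyl mixed anhydride, run without a nucleophilic catalyst, should acylate the secondary C2 hydroxyl only and is the established way to form angelates without Z-to-E isomerisation to the tiglate.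

**Compound list**

1 | (R)-4-(tert-butyldimethylsilyloxy)cyclopent-2-en-1-one | CC(C)(C)[Si](C)(C)O[C@H]1C=CC(=O)C1 | starting material
2 | (3R,4R)-4-(tert-butyldimethylsilyloxy)-3-methyl-1-(trimethylsilyloxy)cyclopent-1-ene (methyl trans to OTBS) | CC(C)(C)[Si](C)(C)O[C@H]1[C@H](C)C=C(O[Si](C)(C)C)C1 | intermediate
3 | (R)-4-(tert-butyldimethylsilyloxy)-3-methylcyclopent-2-en-1-one | CC(C)(C)[Si](C)(C)O[C@H]1C(C)=CC(=O)C1 | intermediate
4 | (R)-4-(tert-butyldimethylsilyloxy)-2-iodo-3-methylcyclopent-2-en-1-one | CC(C)(C)[Si](C)(C)O[C@H]1C(C)=C(I)C(=O)C1 | intermediate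
5 | tributyl(1-ethoxyethenyl)stannane | CCCC[Sn](CCCC)(CCCC)C(=C)OCC | starting material
6 | (R)-4-(tert-butyldimethylsilyloxy)-2-(1-ethoxyethenyl)-3-methylcyclopent-2-en-1-one | CC(C)(C)[Si](C)(C)O[C@H]1C(C)=C(C(=C)OCC)C(=O)C1 | intermediate
7 | isopropylmagnesium chloride | CC(C)[Mg]Cl | starting material
8 | (1R,4R)-4-(tert-butyldimethylsilyloxy)-2-(1-ethoxyethenyl)-3-methyl-1-(propan-2-yl)cyclopent-2-en-1-ol (OH cis to OTBS) | CC(C)(C)[Si](C)(C)O[C@@H]1C[C@@](O)(C(C)C)C(C(=C)OCC)=C1C | intermediate
9 | tert-butyl{[(1R,4R)-3-(1-ethoxyethenyl)-2-methyl-4-(propan-2-yl)-4-(triethylsilyloxy)cyclopent-2-en-1-yl]oxy}dimethylsilane (ring A diene) | CC(C)(C)[Si](C)(C)O[C@@H]1C[C@@](O[Si](CC)(CC)CC)(C(C)C)C(C(=C)OCC)=C1C | intermediate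
10 | 3-chlorobutan-2-one (racemic) | CC(Cl)C(C)=O | starting material
11 | 1-methyl-2-oxyallyl cation (zwitterion) | C[CH+]C([O-])=C | intermediate
12 | (1R,2R,4R)-2-(tert-butyldimethylsilyloxy)-6-ethoxy-4-(triethylsilyloxy)dauc-5-en-9-one (C8 epimer mixture) | CC(C)(C)[Si](C)(C)O[C@@H]1C[C@@](O[Si](CC)(CC)CC)(C(C)C)C2=C(OCC)CC(C)C(=O)C[C@]21C | intermediate
13 | (1R,2R,4R)-2-(tert-butyldimethylsilyloxy)-4-(triethylsilyloxy)daucane-6,9-dione (C5/C8 epimer mixture) | CC(C)(C)[Si](C)(C)O[C@@H]1C[C@@](O[Si](CC)(CC)CC)(C(C)C)C2C(=O)CC(C)C(=O)C[C@]21C | intermediate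
14 | (1R,2R,4R)-2-(tert-butyldimethylsilyloxy)-4-hydroxydaucane-6,9-dione (C5/C8 epimer mixture) | CC(C)(C)[Si](C)(C)O[C@@H]1C[C@@](O)(C(C)C)C2C(=O)CC(C)C(=O)C[C@]21C | intermediate
15 | (1R,2R,4R,5R)-2-(tert-butyldimethylsilyloxy)-4-hydroxydaucane-6,9-dione (trans-fused, H5 α; C8 epimers) | CC(C)(C)[Si](C)(C)O[C@@H]1C[C@@](O)(C(C)C)[C@@H]2C(=O)CC(C)C(=O)C[C@]21C | intermediate
16 | (1R,2R,4R,5S,6S)-2-(tert-butyldimethylsilyloxy)-4,6-dihydroxydaucan-9-one (6α-OH; C8 epimers) | CC(C)(C)[Si](C)(C)O[C@@H]1C[C@@](O)(C(C)C)[C@@H]2[C@@H](O)CC(C)C(=O)C[C@]21C | intermediate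
17 | 4-methoxybenzoyl chloride | COc1ccc(cc1)C(Cl)=O | starting material
18 | (1R,2R,4R,5S,6S)-2-(tert-butyldimethylsilyloxy)-4-hydroxy-9-oxodaucan-6-yl 4-methoxybenzoate (C8 epimers) | CC(C)(C)[Si](C)(C)O[C@@H]1C[C@@](O)(C(C)C)[C@@H]2[C@@H](OC(=O)c3ccc(OC)cc3)CC(C)C(=O)C[C@]21C | intermediate
19 | (1R,2R,4R,5S,6S)-2-(tert-butyldimethylsilyloxy)-4,9-bis(trimethylsilyloxy)dauc-8-en-6-yl 4-methoxybenzoate | CC(C)(C)[Si](C)(C)O[C@@H]1C[C@@](O[Si](C)(C)C)(C(C)C)[C@@H]2[C@@H](OC(=O)c3ccc(OC)cc3)CC(C)=C(O[Si](C)(C)C)C[C@]21C | intermediate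
20 | caesium (1R,2R,4R,5S,6S)-2-(tert-butyldimethylsilyloxy)-6-(4-methoxybenzoyloxy)-4-(trimethylsilyloxy)dauc-8-en-9-olate | CC(C)(C)[Si](C)(C)O[C@@H]1C[C@@](O[Si](C)(C)C)(C(C)C)[C@@H]2[C@@H](OC(=O)c3ccc(OC)cc3)CC(C)=C([O-])C[C@]21C.[Cs+] | intermediate
21 | (1R,2R,4R,5S,6S)-2-(tert-butyldimethylsilyloxy)-9-(trifluoromethanesulfonyloxy)-4-(trimethylsilyloxy)dauc-8-en-6-yl 4-methoxybenzoate | CC(C)(C)[Si](C)(C)O[C@@H]1C[C@@](O[Si](C)(C)C)(C(C)C)[C@@H]2[C@@H](OC(=O)c3ccc(OC)cc3)CC(C)=C(OS(=O)(=O)C(F)(F)F)C[C@]21C | intermediate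
22 | (1R,2R,4R,5S,6S)-2-(tert-butyldimethylsilyloxy)-4-(trimethylsilyloxy)dauc-8-en-6-yl 4-methoxybenzoate | CC(C)(C)[Si](C)(C)O[C@@H]1C[C@@](O[Si](C)(C)C)(C(C)C)[C@@H]2[C@@H](OC(=O)c3ccc(OC)cc3)CC(C)=CC[C@]21C | intermediate
23 | (1R,2R,4R,5S,6S)-2,4-dihydroxydauc-8-en-6-yl 4-methoxybenzoate | O[C@@H]1C[C@@](O)(C(C)C)[C@@H]2[C@@H](OC(=O)c3ccc(OC)cc3)CC(C)=CC[C@]21C | intermediate
24 | angelic acid, (Z)-2-methylbut-2-enoic acid | C/C=C(/C)C(=O)O | starting material
25 | (Z)-2-methylbut-2-enoic 2,4,6-trichlorobenzoic anhydride | C/C=C(/C)C(=O)OC(=O)c1c(Cl)cc(Cl)cc1Cl | intermediate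
26 | (1R,2R,4R,5S,6S)-4-hydroxy-6-(4-methoxybenzoyloxy)dauc-8-en-2-yl (Z)-2-methylbut-2-enoate (CNP0204191.1) | C/C=C(/C)C(=O)O[C@@H]1C[C@@](O)(C(C)C)[C@@H]2[C@@H](OC(=O)c3ccc(OC)cc3)CC(C)=CC[C@]21C | target

**Step count**

Total steps: 15. Longest linear sequence: 15 steps (1 to 26).

**Steps most likely to fail**

1. Step 6 (key cycloaddition). What may go wrong: the crowded C1 terminus may fail to close ring B, so that the intermediate cation is lost to solvent capture, proton loss or five-membered ring closure at C6. Coupling through the wrong oxyallyl terminus and poor facial selectivity at C1 are further risks. Fallback: setting out from 9, the three-carbon unit is introduced as 2-(triisopropylsilyloxy)but-2-enal with Sc(OTf)3 in CH2Cl2 at −78 °C, a Lewis acid-promoted (4+3) annulation of 2-silyloxy enals. C7 can only add in conjugate fashion to the methyl-bearing β-carbon, so the regiochemistry is fixed, and the silyl enol ether carbon then closes on C1. After silyl transfer this should give (1R,2R,4R)-2-(tert-butyldimethylsilyloxy)-6-ethoxy-4-(triethylsilyloxy)-10-(triisopropylsilyloxy)dauc-5-en-9-one F1. SmI2 in THF/MeOH then cleaves the α-silyloxy C–O bond of the ketone reductively, and the route is rejoined at 12.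

2. Step 8 (C5 equilibration). What may go wrong: the epimerisation at C5 may be incomplete or may leave too much cis-fused ketol, and the free ketol may open by retro-aldol cleavage or lose the C4 oxygen by β-elimination under the base. Fallback: setting out from the ketol mixture 14, the base treatment is left out and the mixture is reduced directly with Me4NBH(OAc)3 in MeCN/AcOH. Only the trans-fused epimer, whose C6 carbonyl is cis to the C4 hydroxyl, can receive hydride through the boron chelate, so the reduction acts as a kinetic selection. Diol 16 is separated from unreduced cis-fused ketol, which is re-equilibrated on a weakly basic support and resubmitted. The route is rejoined at 16 and no compound outside the list is made (F0).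

3. Step 11 (regiochemistry of enolisation). What may go wrong: enolisation toward C10 instead of C8 would lead to the C9=C10 alkene, and the iodosilane may attack the ester. Fallback: setting out from 18, the ketone is reduced with NaBH4 in MeOH to (1R,2R,4R,5S,6S)-2-(tert-butyldimethylsilyloxy)-4,9-dihydroxydaucan-6-yl 4-methoxybenzoate F2 (C8/C9 epimers). The secondary hydroxyl is mesylated (MsCl, Et3N, CH2Cl2; the tertiary hydroxyl does not react) to give (1R,2R,4R,5S,6S)-2-(tert-butyldimethylsilyloxy)-4-hydroxy-9-(methanesulfonyloxy)daucan-6-yl 4-methoxybenzoate F3. E2 elimination with DBU in hot toluene toward the tertiary C8–H (Zaitsev) should give (1R,2R,4R,5S,6S)-2-(tert-butyldimethylsilyloxy)-4-hydroxydauc-8-en-6-yl 4-methoxybenzoate F4. Buffered HF·pyridine in THF removes the TBS ether, and the route is rejoined at 23.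

**Further compounds**

F1 | step 6 | (1R,2R,4R)-2-(tert-butyldimethylsilyloxy)-6-ethoxy-4-(triethylsilyloxy)-10-(triisopropylsilyloxy)dauc-5-en-9-one | CC(C)(C)[Si](C)(C)O[C@@H]1C[C@@](O[Si](CC)(CC)CC)(C(C)C)C2=C(OCC)CC(C)C(=O)C(O[Si](C(C)C)(C(C)C)C(C)C)[C@]21C
F0 | step 8 | none | none
F2 | step 11 | (1R,2R,4R,5S,6S)-2-(tert-butyldimethylsilyloxy)-4,9-dihydroxydaucan-6-yl 4-methoxybenzoate | CC(C)(C)[Si](C)(C)O[C@@H]1C[C@@](O)(C(C)C)[C@@H]2[C@@H](OC(=O)c3ccc(OC)cc3)CC(C)C(O)C[C@]21C
F3 | step 11 | (1R,2R,4R,5S,6S)-2-(tert-butyldimethylsilyloxy)-4-hydroxy-9-(methanesulfonyloxy)daucan-6-yl 4-methoxybenzoate | CC(C)(C)[Si](C)(C)O[C@@H]1C[C@@](O)(C(C)C)[C@@H]2[C@@H](OC(=O)c3ccc(OC)cc3)CC(C)C(OS(C)(=O)=O)C[C@]21C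
F4 | step 11 | (1R,2R,4R,5S,6S)-2-(tert-butyldimethylsilyloxy)-4-hydroxydauc-8-en-6-yl 4-methoxybenzoate | CC(C)(C)[Si](C)(C)O[C@@H]1C[C@@](O)(C(C)C)[C@@H]2[C@@H](OC(=O)c3ccc(OC)cc3)CC(C)=CC[C@]21C
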